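**Retrosynthetic overview**
1. Target 28 ⇐ NaBH4 reduction of the dimeric dihydroflavonol 27 (sets C4 of the lower unit, 3,4-trans) ⇐ deacetylation and debenzylation of ketone 25.
2. The C3–O bonds of both units (Baeyer–Villiger oxidation of C3-acetyl groups, retention) and the lower C4=O (from a benzylic 4-OMe) are unmasked only after both pyran rings exist.
3. Upper pyran ring and the C4(upper)–C6(lower) bond: [4+2] hetero-Diels–Alder of an aryl-substituted o-quinone methide (lower-unit aryllithium + salicylaldehyde carbonate 4) with the (S)-lactate-derived E-styrene 14.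
4. Lower pyran ring: [4+2] hetero-Diels–Alder of a 4-methoxy-o-quinone methide (from bromosalicylaldehyde 3) with the (R)-lactate-derived E-styrene 10.
5. Ring order: lower pyran ring, then upper pyran ring; all benzene rings are bought; every stereocentre traces back to methyl (R)-lactate or ethyl (S)-lactate.

Assumption: compounds 17–24 are drawn as the all-trans C4 epimer of the lower unit; its C4 epimer, if formed, converges on the same ketone 25, and C4 is fixed in step 17.

The facial selectivities quoted for the two cycloadditions (steps 9 and 10) are predictions from allylic 1,2-induction models, not precedented values; the minor diastereomers are separable because the lactate stereocentre is still present.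

**Step 1**
Reactants: 1 2,3,4-trihydroxybenzaldehyde
Product: 2 3,4-bis(benzyloxy)-2-hydroxybenzaldehyde
Conditions: BnBr (2.1 equiv), K2CO3, DMF, rt
Reagents that add atoms: benzyl bromide BrCc1ccccc1
Why: Williamson etherification in which the 2-OH, hydrogen-bonded to the formyl group, is the least reactive phenol and stays free.

**Step 2**
Reactants: 2 3,4-bis(benzyloxy)-2-hydroxybenzaldehyde
Product: 3 3,4-bis(benzyloxy)-5-bromo-2-hydroxybenzaldehyde
Conditions: NBS, MeCN, 0 °C
Reagents that add atoms: N-bromosuccinimide O=C1CCC(=O)N1Br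
Why: Electrophilic aromatic bromination goes para to the free phenol (ortho to OBn, meta to CHO) and gives the 5-bromide, the future C6 handle of the lower unit.

**Step 3**
Reactants: 2 3,4-bis(benzyloxy)-2-hydroxybenzaldehyde
Product: 4 tert-butyl [2,3-bis(benzyloxy)-6-formylphenyl] carbonate
Conditions: Boc2O, iPr2NEt, DMAP (cat.), THF, rt
Reagents that add atoms: di-tert-butyl dicarbonate CC(C)(C)OC(=O)OC(=O)OC(C)(C)C
Why: O-acylation of the phenol gives the aryl carbonate needed later for the Boc-transfer/elimination route to an o-quinone methide.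

**Step 4**
Reactants: 5 4-(benzyloxy)benzyl chloride
Product: 6 diethyl [4-(benzyloxy)benzyl]phosphonate
Conditions: P(OEt)3, neat, 150 °C
Reagents that add atoms: triethyl phosphite CCOP(OCC)OCC
Why: Michaelis–Arbuzov reaction of a reactive benzylic chloride.

**Step 5**
Reactants: 7 methyl (R)-lactate
Product: 8 methyl (R)-2-[(tert-butyldiphenylsilyl)oxy]propanoate
Conditions: TBDPSCl, imidazole, DMF, rt
Reagents that add atoms: tert-butyl(chloro)diphenylsilane CC(C)(C)[Si](Cl)(c1ccccc1)c1ccccc1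
Why: Silyl ether formation at oxygen; no bond to the bought (R) stereocentre is touched.

**Step 6**
Reactants: 8 methyl (R)-2-[(tert-butyldiphenylsilyl)oxy]propanoate; 6 diethyl [4-(benzyloxy)benzyl]phosphonate
Product: 10 tert-butyl{[(2R,3E)-4-[4-(benzyloxy)phenyl]but-3-en-2-yl]oxy}diphenylsilane, via aldehyde 9 (not isolated)
Conditions: iBu2AlH, CH2Cl2, −78 °C; then 6 pre-treated with KOtBu in THF, −78 °C to rt
Reagents that add atoms: none
Why: Partial ester reduction followed in the same flask by Horner–Wadsworth–Emmons olefination with the benzylic phosphonate anion gives the E-alkene without isolating the epimerisable α-silyloxy aldehyde.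

**Step 7**
Reactants: 11 ethyl (S)-lactate
Product: 12 ethyl (S)-2-[(tert-butyldiphenylsilyl)oxy]propanoate
Conditions: TBDPSCl, imidazole, DMF, rt
Reagents that add atoms: tert-butyl(chloro)diphenylsilane CC(C)(C)[Si](Cl)(c1ccccc1)c1ccccc1
Why: Silyl ether formation at oxygen; the bought (S) stereocentre is untouched.

**Step 8**
Reactants: 12 ethyl (S)-2-[(tert-butyldiphenylsilyl)oxy]propanoate; 6 diethyl [4-(benzyloxy)benzyl]phosphonate
Product: 14 tert-butyl{[(2S,3E)-4-[4-(benzyloxy)phenyl]but-3-en-2-yl]oxy}diphenylsilane, via aldehyde 13 (not isolated)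
Conditions: iBu2AlH, CH2Cl2, −78 °C; then 6 pre-treated with KOtBu in THF, −78 °C to rt
Reagents that add atoms: none
Why: One-pot partial reduction and Horner–Wadsworth–Emmons olefination as in step 6, giving the enantiomeric E-alkene.

**Step 9**
Reactants: 3 3,4-bis(benzyloxy)-5-bromo-2-hydroxybenzaldehyde; 10 tert-butyl{[(2R,3E)-4-[4-(benzyloxy)phenyl]but-3-en-2-yl]oxy}diphenylsilane
Product: 17 (2S,3S,4S)-7,8-bis(benzyloxy)-2-[4-(benzyloxy)phenyl]-6-bromo-3-[(1R)-1-(tert-butyldiphenylsilyloxy)ethyl]-4-methoxychromane, via dimethyl acetal 15 (not isolated), via methoxy-o-quinone methide 16 (not isolated)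
Conditions: HC(OMe)3 (1.5 equiv), Sc(OTf)3 (5 mol %), CH2Cl2, −20 °C to rt
Reagents that add atoms: trimethyl orthoformate COC(OC)OC
Why: The acetal ionises to a 4-methoxy-o-quinone methide that undergoes an inverse-electron-demand hetero-Diels–Alder [4+2] cycloaddition with E-alkene 10 (ring oxygen to the cation-stabilising benzylic carbon); suprafacial addition makes C2/C3 trans, and addition anti to the silyloxy group of the H-eclipsed (R)-allylic stereocentre fixes the absolute sense of C2 and C3 (predicted dr roughly 5:1, minor isomer removed by chromatography).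

**Step 10**
Reactants: 17 (2S,3S,4S)-7,8-bis(benzyloxy)-2-[4-(benzyloxy)phenyl]-6-bromo-3-[(1R)-1-(tert-butyldiphenylsilyloxy)ethyl]-4-methoxychromane; 4 tert-butyl [2,3-bis(benzyloxy)-6-formylphenyl] carbonate; 14 tert-butyl{[(2S,3E)-4-[4-(benzyloxy)phenyl]but-3-en-2-yl]oxy}diphenylsilane
Product: 21 protected 4→6 biflavan bis(silyl ether) (upper all-trans chroman-4-yl unit with (1S)-1-silyloxyethyl at C3 on C6 of the lower unit; pyran stereocentres as in 28), via aryllithium 18 (not isolated), via alkoxide adduct 19 (not isolated), via o-quinone methide 20 (not isolated)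
Conditions: n-BuLi, THF, −78 °C; 4; then MgBr2·OEt2, 14 (2 equiv), −78 °C to rt
Reagents that add atoms: none
Why: Br/Li exchange, addition to the aldehyde and Boc transfer/β-elimination give an E-configured aryl-substituted o-quinone methide whose endo hetero-Diels–Alder [4+2] cycloaddition with E-alkene 14 closes the upper pyran ring on C6 of the lower unit; the E-alkene gives 2,3-trans, the endo aryl gives 2,4-cis (hence 3,4-trans), and the (S)-allylic silyloxy stereocentre selects the face as in step 9 but in the mirror-image sense.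

**Step 11**
Reactants: 21 protected biflavan bis(silyl ether)
Product: 22 biflavan diol (1-hydroxyethyl group at C3 of each unit)
Conditions: Bu4NF, THF, rt to 45 °C
Reagents that add atoms: none
Why: Fluoride-mediated desilylation frees both secondary carbinols and leaves benzyl and methyl ethers untouched.

**Step 12**
Reactants: 22 biflavan diol
Product: 23 biflavan bis(methyl ketone) (3-acetyl in each unit)
Conditions: Dess–Martin periodinane, CH2Cl2, 0 °C to rt
Reagents that add atoms: none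
Why: Dess–Martin oxidation of both carbinols under near-neutral conditions; the C3 acetyl groups sit equatorial in the all-trans rings, which is also their thermodynamic configuration.

**Step 13**
Reactants: 23 biflavan bis(methyl ketone)
Product: 24 biflavan 3,3-diacetate (3-OAc in each unit, lower unit 4-OMe)
Conditions: mCPBA (6 equiv), CH2Cl2, rt to 40 °C
Reagents that add atoms: meta-chloroperbenzoic acid OOC(=O)c1cccc(Cl)c1
Why: Double Baeyer–Villiger oxidation in which the secondary ring carbon migrates in preference to methyl with retention, turning each C3–acetyl bond into the C3–O bond of the target.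

**Step 14**
Reactants: 24 biflavan 3,3-diacetate
Product: 25 biflavan diacetate with a C4 ketone in the lower unit (3-acetoxychroman-4-one)
Conditions: DDQ (1.5 equiv), CH2Cl2/H2O 10:1, 0 °C to rt
Reagents that add atoms: water O
Why: DDQ abstracts hydride from the α-methoxy benzylic C4–H of the electron-rich lower ring A (the oxidative benzyl-ether cleavage mode) and water collapses the oxocarbenium ion to the ketone; the hindered diarylmethine C4–H of the upper unit is less hydridic.

**Step 15**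
Reactants: 25 biflavan diacetate C4 ketone
Product: 26 hexa-O-benzyl dimer with free 3-OH groups (lower unit trans-dihydroflavonol)
Conditions: K2CO3 (0.2 equiv), MeOH/THF, 0 °C, argon
Reagents that add atoms: none
Why: Base-catalysed transesterification removes both acetates; the trans-dihydroflavonol is the thermodynamic epimer, so C2/C3 of the lower unit are not at risk.

**Step 16**
Reactants: 26 hexa-O-benzyl dimer
Product: 27 free hexaphenol: (2R,3R)-dihydroflavonol lower unit carrying the (2S,3R,4S) upper flavan-3-ol unit at C6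
Conditions: H2 (1 atm), Pd(OH)2/C, THF/MeOH, rt
Reagents that add atoms: none
Why: Hydrogenolysis of the six benzyl ethers, done at the ketone stage because a C4 benzylic alcohol para to a free phenol would itself be hydrogenolysed.

**Step 17**
Reactants: 27 free hexaphenol ketone
Product: 28 target
Conditions: NaBH4, EtOH, 0 °C
Reagents that add atoms: none
Why: Hydride reduction of the dihydroflavonol carbonyl by axial attack on the half-chair with equatorial 2-aryl and 3-OH gives the equatorial, 3,4-trans (4R) alcohol.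

**Compound list**
1 | 2,3,4-trihydroxybenzaldehyde | O=Cc1ccc(O)c(O)c1O | starting material
2 | 3,4-bis(benzyloxy)-2-hydroxybenzaldehyde | O=Cc1ccc(OCc2ccccc2)c(OCc2ccccc2)c1O | intermediate
3 | 3,4-bis(benzyloxy)-5-bromo-2-hydroxybenzaldehyde | O=Cc1cc(Br)c(OCc2ccccc2)c(OCc2ccccc2)c1O | intermediate
4 | tert-butyl [2,3-bis(benzyloxy)-6-formylphenyl] carbonate | O=Cc1ccc(OCc2ccccc2)c(OCc2ccccc2)c1OC(=O)OC(C)(C)C | intermediate
5 | 4-(benzyloxy)benzyl chloride | ClCc1ccc(OCc2ccccc2)cc1 | starting material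
6 | diethyl [4-(benzyloxy)benzyl]phosphonate | CCOP(=O)(Cc1ccc(OCc2ccccc2)cc1)OCC | intermediate
7 | methyl (R)-lactate | C[C@@H](O)C(=O)OC | starting material
8 | methyl (R)-2-[(tert-butyldiphenylsilyl)oxy]propanoate | C[C@@H](O[Si](c1ccccc1)(c1ccccc1)C(C)(C)C)C(=O)OC | intermediate
9 | (R)-2-[(tert-butyldiphenylsilyl)oxy]propanal | C[C@@H](O[Si](c1ccccc1)(c1ccccc1)C(C)(C)C)C=O | intermediate
10 | tert-butyl{[(2R,3E)-4-[4-(benzyloxy)phenyl]but-3-en-2-yl]oxy}diphenylsilane | C[C@@H](O[Si](c1ccccc1)(c1ccccc1)C(C)(C)C)/C=C/c1ccc(OCc2ccccc2)cc1 | intermediate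
11 | ethyl (S)-lactate | C[C@H](O)C(=O)OCC | starting material
12 | ethyl (S)-2-[(tert-butyldiphenylsilyl)oxy]propanoate | C[C@H](O[Si](c1ccccc1)(c1ccccc1)C(C)(C)C)C(=O)OCC | intermediate
13 | (S)-2-[(tert-butyldiphenylsilyl)oxy]propanal | C[C@H](O[Si](c1ccccc1)(c1ccccc1)C(C)(C)C)C=O | intermediate
14 | tert-butyl{[(2S,3E)-4-[4-(benzyloxy)phenyl]but-3-en-2-yl]oxy}diphenylsilane | C[C@H](O[Si](c1ccccc1)(c1ccccc1)C(C)(C)C)/C=C/c1ccc(OCc2ccccc2)cc1 | intermediate
15 | 2,3-bis(benzyloxy)-4-bromo-6-(dimethoxymethyl)phenol | COC(OC)c1cc(Br)c(OCc2ccccc2)c(OCc2ccccc2)c1O | intermediate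
16 | (6E)-2,3-bis(benzyloxy)-4-bromo-6-(methoxymethylidene)cyclohexa-2,4-dien-1-one | CO/C=C1\C=C(Br)C(OCc2ccccc2)=C(OCc2ccccc2)C1=O | intermediate
17 | (2S,3S,4S)-7,8-bis(benzyloxy)-2-[4-(benzyloxy)phenyl]-6-bromo-3-[(1R)-1-(tert-butyldiphenylsilyloxy)ethyl]-4-methoxychromane (all-trans) | c1ccccc1COc1ccc([C@H]2Oc3c(cc(Br)c(OCc4ccccc4)c3OCc3ccccc3)[C@@H](OC)[C@@H]2[C@@H](C)O[Si](c2ccccc2)(c2ccccc2)C(C)(C)C)cc1 | intermediate
18 | 6-lithio analogue of 17 (aryllithium) | c1ccccc1COc1ccc([C@H]2Oc3c(cc([Li])c(OCc4ccccc4)c3OCc3ccccc3)[C@@H](OC)[C@@H]2[C@@H](C)O[Si](c2ccccc2)(c2ccccc2)C(C)(C)C)cc1 | intermediate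
19 | lithium alkoxide adduct of 18 and 4 (carbinol carbon unassigned) | c1ccccc1COc1ccc([C@H]2Oc3c(cc(C(O[Li])c4ccc(OCc5ccccc5)c(OCc5ccccc5)c4OC(=O)OC(C)(C)C)c(OCc4ccccc4)c3OCc3ccccc3)[C@@H](OC)[C@@H]2[C@@H](C)O[Si](c2ccccc2)(c2ccccc2)C(C)(C)C)cc1 | intermediate
20 | E-o-quinone methide: 2,3-bis(benzyloxy)-6-(arylmethylidene)cyclohexa-2,4-dien-1-one, aryl = debrominated 17 bonded at C6 | c1ccccc1COc1ccc([C@H]2Oc3c(cc(/C=C4\C=CC(OCc5ccccc5)=C(OCc5ccccc5)C4=O)c(OCc4ccccc4)c3OCc3ccccc3)[C@@H](OC)[C@@H]2[C@@H](C)O[Si](c2ccccc2)(c2ccccc2)C(C)(C)C)cc1 | intermediate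
21 | protected 4→6 biflavan bis(silyl ether): upper all-trans 7,8-bis(benzyloxy)-2-[4-(benzyloxy)phenyl]-3-[(1S)-1-silyloxyethyl]chroman-4-yl on C6 of the lower unit of 17 | c1ccccc1COc1ccc([C@H]2Oc3c(cc([C@H]4c5ccc(OCc6ccccc6)c(OCc6ccccc6)c5O[C@@H](c5ccc(OCc6ccccc6)cc5)[C@@H]4[C@H](C)O[Si](c4ccccc4)(c4ccccc4)C(C)(C)C)c(OCc4ccccc4)c3OCc3ccccc3)[C@@H](OC)[C@@H]2[C@@H](C)O[Si](c2ccccc2)(c2ccccc2)C(C)(C)C)cc1 | intermediate
22 | biflavan diol (lower (1R)- and upper (1S)-1-hydroxyethyl at C3) | c1ccccc1COc1ccc([C@H]2Oc3c(cc([C@H]4c5ccc(OCc6ccccc6)c(OCc6ccccc6)c5O[C@@H](c5ccc(OCc6ccccc6)cc5)[C@@H]4[C@H](C)O)c(OCc4ccccc4)c3OCc3ccccc3)[C@@H](OC)[C@@H]2[C@@H](C)O)cc1 | intermediate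
23 | biflavan bis(methyl ketone) (3-acetyl in each unit) | c1ccccc1COc1ccc([C@H]2Oc3c(cc([C@H]4c5ccc(OCc6ccccc6)c(OCc6ccccc6)c5O[C@@H](c5ccc(OCc6ccccc6)cc5)[C@@H]4C(C)=O)c(OCc4ccccc4)c3OCc3ccccc3)[C@@H](OC)[C@@H]2C(C)=O)cc1 | intermediate
24 | biflavan 3,3-diacetate (lower unit 4-OMe) | c1ccccc1COc1ccc([C@H]2Oc3c(cc([C@H]4c5ccc(OCc6ccccc6)c(OCc6ccccc6)c5O[C@@H](c5ccc(OCc6ccccc6)cc5)[C@@H]4OC(C)=O)c(OCc4ccccc4)c3OCc3ccccc3)[C@@H](OC)[C@@H]2OC(C)=O)cc1 | intermediate
25 | diacetate with lower-unit C4 ketone | c1ccccc1COc1ccc([C@H]2Oc3c(cc([C@H]4c5ccc(OCc6ccccc6)c(OCc6ccccc6)c5O[C@@H](c5ccc(OCc6ccccc6)cc5)[C@@H]4OC(C)=O)c(OCc4ccccc4)c3OCc3ccccc3)C(=O)[C@@H]2OC(C)=O)cc1 | intermediate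
26 | hexa-O-benzyl dimer, free 3-OH groups, lower unit trans-dihydroflavonol | c1ccccc1COc1ccc([C@H]2Oc3c(cc([C@H]4c5ccc(OCc6ccccc6)c(OCc6ccccc6)c5O[C@@H](c5ccc(OCc6ccccc6)cc5)[C@@H]4O)c(OCc4ccccc4)c3OCc3ccccc3)C(=O)[C@@H]2O)cc1 | intermediate
27 | free hexaphenol: (2R,3R)-3,7,8-trihydroxy-2-(4-hydroxyphenyl)chroman-4-one bearing at C6 the (2S,3R,4S)-3,7,8-trihydroxy-2-(4-hydroxyphenyl)chroman-4-yl unit | Oc1ccc([C@H]2Oc3c(cc([C@H]4c5ccc(O)c(O)c5O[C@@H](c5ccc(O)cc5)[C@@H]4O)c(O)c3O)C(=O)[C@@H]2O)cc1 | intermediate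
28 | target: lower (2R,3S,4R)-flavan-3,4-diol unit linked at C6 to C4 of the upper (2S,3R,4S)-flavan-3-ol unit | Oc1ccc([C@H]2Oc3c(cc([C@H]4c5ccc(O)c(O)c5O[C@@H](c5ccc(O)cc5)[C@@H]4O)c(O)c3O)[C@@H](O)[C@@H]2O)cc1 | target

**Totals**
Total step count: 17. Longest linear sequence: 11 steps (5, 6, 9, 10, 11, 12, 13, 14, 15, 16, 17; the sequence 1, 2, 9–17 is equally long).

**Steps most likely to fail**

Step 9 (acid-triggered three-component cycloaddition; the allylic silyl ether of 10 may ionise, and facial control may be modest).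

Step 10 (one-pot anionic o-quinone methide generation and cycloaddition with a large aryllithium). The fallback sets out from 17 and returns at 21. Aryllithium 18 is added to aldehyde 2 that has first been deprotonated with one equivalent of n-BuLi, and the o-hydroxybenzhydrol F1 is isolated. F1 is condensed with PhB(OH)2 (toluene, Dean–Stark) to the cyclic phenylboronate (4-aryl-2-phenyl-4H-1,3,2-benzodioxaborin) F2. Thermolysis of F2 with 14 in toluene at 140–160 °C releases the same o-quinone methide 20 by cycloreversion under neutral, salt-free conditions, and its [4+2] addition to 14 gives 21.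

Step 14 (chemoselective DDQ oxidation in the presence of the upper diarylmethine C–H and six benzyl ethers). The fallback sets out from 24 and returns at 25. The benzylic methyl ether of 24 is exchanged for hydroxyl by SN1 hydrolysis (Sc(OTf)3 cat., MeCN/H2O, 40 °C) to give the lower-unit 4-hydroxy diacetate F3 as a C4 epimer mixture. Dess–Martin oxidation of F3 then gives ketone 25, so both epimers converge and no hydride abstraction is needed.

**Further compounds**
F1 | step 10 | o-hydroxybenzhydrol from 18 and 2 (carbinol carbon unassigned) | c1ccccc1COc1ccc([C@H]2Oc3c(cc(C(O)c4ccc(OCc5ccccc5)c(OCc5ccccc5)c4O)c(OCc4ccccc4)c3OCc3ccccc3)[C@@H](OC)[C@@H]2[C@@H](C)O[Si](c2ccccc2)(c2ccccc2)C(C)(C)C)cc1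
F2 | step 10 | cyclic phenylboronate of F1 (7,8-bis(benzyloxy)-2-phenyl-4-aryl-4H-1,3,2-benzodioxaborin) | c1ccccc1COc1ccc([C@H]2Oc3c(cc(C4OB(c5ccccc5)Oc5c4ccc(OCc6ccccc6)c5OCc5ccccc5)c(OCc4ccccc4)c3OCc3ccccc3)[C@@H](OC)[C@@H]2[C@@H](C)O[Si](c2ccccc2)(c2ccccc2)C(C)(C)C)cc1
F3 | step 14 | lower-unit 4-hydroxy analogue of 24 (trans epimer drawn) | c1ccccc1COc1ccc([C@H]2Oc3c(cc([C@H]4c5ccc(OCc6ccccc6)c(OCc6ccccc6)c5O[C@@H](c5ccc(OCc6ccccc6)cc5)[C@@H]4OC(C)=O)c(OCc4ccccc4)c3OCc3ccccc3)[C@@H](O)[C@@H]2OC(C)=O)cc1
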